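## Retrosynthetic overview

1. The dihydrofuran ring (O1–C2–C3–C3a–C7a) is cut at C3a–C3 and O1–C2, giving 5-iodovanillin (ring C) and the (E)-cinnamyl silyl ether 15, which already carries rings A and B and the erythro glycerol unit. One enantioselective palladium-catalysed [3+2] heteroannulation makes both bonds and both ring stereocentres.
2. Enabling feature: O1 and C3a are ortho neighbours on ring C (an ortho-iodophenol in the precursor), C2 is benzylic to the electron-rich ring B, and C2=C3 is an E-styrene-type alkene. Palladium delivered to C2 is therefore held as a ring-B-stabilised benzyl and captured by O1.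
3. The 8-O-4' ether between rings A and B comes from an Evans syn-aldol of an aryloxyacetyl oxazolidinone (from sinapyl alcohol) with O-silyl vanillin (threo, 7R,8S). Reduction of the auxiliary and Mitsunobu inversion at the benzylic carbon give the erythro (7S,8R) series.
4. Ring order: rings A, B and C are bought as arenes (vanillin, sinapyl alcohol, 5-iodovanillin). The dihydrofuran ring is the only ring built (step 11), and a global desilylation ends the route.

Key step: step 11

Remark (assumption): the aryloxyacetyl imide is taken to react with the same facial sense as glycolate and propionyl imides in the boron aldol, and the antipode of the bisphosphine in step 11 that gives the 3S sense is fixed by a small test reaction. TBS = tert-butyldimethylsilyl.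

## Route

Step 1
Reactants: 1 vanillin
Product: 2 4-(TBS-oxy)-3-methoxybenzaldehyde
Conditions: TBSCl, imidazole, CH2Cl2, 0 °C to rt
Reagents that add atoms: tert-butyldimethylsilyl chloride, CC(C)(C)[Si](C)(C)Cl
Why: Imidazole-promoted silylation of the phenol masks the acidic OH for the boron aldol and installs a fluoride-labile group; no stereocentre is formed.

Step 2
Reactants: 3 (S)-4-benzyloxazolidin-2-one
Product: 5 (S)-4-benzyl-3-(2-bromoacetyl)oxazolidin-2-one, via N-lithio oxazolidinone 4 (not isolated)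
Conditions: n-BuLi, THF, −78 °C; then BrCH2COBr, −78 °C to 0 °C
Reagents that add atoms: bromoacetyl bromide, BrCC(Br)=O
Why: N-Acylation of the lithiated oxazolidinone with an acid bromide is routine and leaves the auxiliary stereocentre untouched.

Step 3
Reactants: 5 (S)-4-benzyl-3-(2-bromoacetyl)oxazolidin-2-one; 6 (E)-sinapyl alcohol
Product: 7 (S)-4-benzyl-3-{2-[4-((E)-3-hydroxyprop-1-enyl)-2,6-dimethoxyphenoxy]acetyl}oxazolidin-2-one
Conditions: K2CO3, acetone, rt, under argon
Reagents that add atoms: none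
Why: Williamson ether synthesis in which only the phenol of 6 is deprotonated by K2CO3 and the phenoxide displaces bromide from the activated α-bromo imide by SN2 faster than it attacks the imide carbonyl; no stereocentre is formed.

Step 4
Reactants: 7 imide with free allylic alcohol
Product: 8 (S)-4-benzyl-3-{2-[4-((E)-3-(TBS-oxy)prop-1-enyl)-2,6-dimethoxyphenoxy]acetyl}oxazolidin-2-one
Conditions: TBSCl, imidazole, CH2Cl2, 0 °C to rt
Reagents that add atoms: tert-butyldimethylsilyl chloride, CC(C)(C)[Si](C)(C)Cl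
Why: Silylation of the primary allylic alcohol gives an ether that, unlike an allylic ester, is not ionised by zerovalent palladium in step 11; no stereocentre is formed.

Step 5
Reactants: 8 aryloxyacetyl imide; 2 4-(TBS-oxy)-3-methoxybenzaldehyde
Product: 10 syn-aldol adduct (2S,3R) on the (S)-auxiliary, via Z-boron enolate 9 (not isolated)
Conditions: Bu2BOTf, iPr2NEt, CH2Cl2, −78 to 0 °C; then 2, −78 to 0 °C; pH 7 buffer, MeOH, H2O2, 0 °C
Reagents that add atoms: none
Why: Evans syn-aldol reaction in which the Z-boron enolate 9 reacts through a Zimmerman–Traxler chair with the benzyl group of the auxiliary shielding one enolate face, so both new stereocentres (2S,3R in the imide, which is 8S,7R threo in lignan numbering) are set by the auxiliary.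

Step 6
Reactants: 10 syn-aldol adduct
Product: 11 threo diol (1R,2R)-1-aryl-2-aryloxypropane-1,3-diol
Conditions: LiBH4, THF, MeOH (1 equiv), 0 °C
Reagents that add atoms: none
Why: Reductive cleavage of the N-acyl oxazolidinone with LiBH4 gives the primary alcohol and returns the auxiliary without touching the silyl ethers or the two stereocentres.

Step 7
Reactants: 11 threo diol
Product: 12 threo alcohol (1R,2R) with the primary hydroxyl as TBS ether
Conditions: TBSCl (1.1 equiv), imidazole, CH2Cl2, 0 °C
Reagents that add atoms: tert-butyldimethylsilyl chloride, CC(C)(C)[Si](C)(C)Cl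
Why: Selective silylation, because the primary hydroxyl reacts much faster than the hindered secondary benzylic one with one equivalent of TBSCl at 0 °C; no stereocentre is touched.

Step 8
Reactants: 12 threo alcohol
Product: 13 erythro 4-nitrobenzoate (1S,2R)
Conditions: PPh3, DIAD, 4-nitrobenzoic acid, THF, 0 °C to rt
Reagents that add atoms: 4-nitrobenzoic acid, OC(=O)c1ccc(cc1)[N+](=O)[O-]
Why: Mitsunobu reaction in which the benzylic hydroxyl is activated as an oxyphosphonium ion and displaced by the carboxylate with inversion (1R to 1S), converting threo into erythro as established for β-O-4 model compounds.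

Step 9
Reactants: 13 erythro 4-nitrobenzoate
Product: 14 erythro alcohol (1S,2R)
Conditions: iBu2AlH, CH2Cl2, −78 °C
Reagents that add atoms: none
Why: Reductive ester cleavage at the acyl carbon frees the alcohol with retention and, unlike basic methanolysis, keeps the aryl silyl ether, so no para-phenoxide is unmasked next to a benzylic ester (quinone methide formation is avoided).

Step 10
Reactants: 14 erythro alcohol
Product: 15 tetra-TBS (E)-alkene (1S,2R)
Conditions: TBSOTf, 2,6-lutidine, CH2Cl2, −78 to 0 °C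
Reagents that add atoms: tert-butyldimethylsilyl triflate, CC(C)(C)[Si](C)(C)OS(=O)(=O)C(F)(F)F
Why: Silyl triflate silylation of the hindered secondary benzylic alcohol removes the last free hydroxyl (which could be oxidised through a palladium alkoxide in step 11) and gives one uniform protecting-group set; no stereocentre is touched.

Step 11
Reactants: 15 tetra-TBS (E)-alkene; 16 5-iodovanillin
Product: 18 tetra-TBS ether of the target (2R,3S), via oxapalladacycle 17 (not isolated)
Conditions: Pd(OAc)2 (10 mol%), (R)-SEGPHOS (12 mol%; antipode if the test reaction demands it), Ag2CO3 (1.5 equiv), 16 (1.5 equiv), toluene, 60 °C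
Reagents that add atoms: none
Why: Proposed new method: the closest known reaction types are the palladium-catalysed oxyarylation of 2H-chromenes with ortho-iodophenols (racemic) and the enantioselective palladium-catalysed heteroannulation or carboetherification of 1,3-dienes and 2,3-dihydrofurans with ortho-halophenols, and what is new is an acyclic (E)-cinnamyl ether under catalyst control. Mechanistically, zerovalent palladium inserts into the C–I bond of 16, Ag2CO3 removes iodide and deprotonates the phenol, and the cationic aryl–palladium bisphosphine complex adds syn across the alkene with the aryl carbon going to the CH2OTBS-bearing carbon (future C3) and palladium to the benzylic carbon (future C2), which is the regiochemistry of Heck arylations of β-substituted styrenes; the aryloxide then binds palladium (oxapalladacycle 17) and C–O reductive elimination with retention closes the dihydrofuran ring at O1–C2, the equivalent of a 5-exo attack of the aryloxide on the benzylic carbon in an intermolecular [3+2] annulation. C3 (S) is set in the enantio-determining insertion by the chiral bisphosphine, the three existing stereocentres being too remote to interfere, and C2 (R) follows from the stereospecific syn addition to the E-alkene, which gives the trans ring that is also the thermodynamically preferred one. The step needs C–O bond formation to outrun β-hydride elimination of the C3–H, and this is secured by the electron-rich ring B, which holds palladium as an η3-benzyl in a cationic chelated complex without a cis-vacant site, and by the ortho-aryloxide, which is delivered intramolecularly. Chemoselectivity is secured by the absence of any free hydroxyl, allylic ester or second carbon–halogen bond in 15 and 16.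

Step 12
Reactants: 18 tetra-TBS ether of the target
Product: 19 target compound CID53356209
Conditions: Bu4NF, AcOH (1:1, excess), THF, 0 °C to rt
Reagents that add atoms: none
Why: Fluoride-mediated cleavage of the one aryl, two primary and one secondary silyl ether, with acetic acid keeping the liberated phenols protonated so that the para-hydroxybenzyl alcohol unit and the aldehyde are not exposed to strong base; no stereocentre is touched.

## Compound list

1 | vanillin (4-hydroxy-3-methoxybenzaldehyde) | COc1cc(C=O)ccc1O | starting material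
2 | 4-[(tert-butyldimethylsilyl)oxy]-3-methoxybenzaldehyde | COc1cc(C=O)ccc1O[Si](C)(C)C(C)(C)C | intermediate
3 | (S)-4-benzyloxazolidin-2-one | O=C1N[C@@H](Cc2ccccc2)CO1 | starting material
4 | N-lithio-(S)-4-benzyloxazolidin-2-one (not isolated) | [Li]N1[C@@H](Cc2ccccc2)COC1=O | intermediate
5 | (S)-4-benzyl-3-(2-bromoacetyl)oxazolidin-2-one | O=C1OC[C@H](Cc2ccccc2)N1C(=O)CBr | intermediate
6 | (E)-sinapyl alcohol, 4-[(E)-3-hydroxyprop-1-en-1-yl]-2,6-dimethoxyphenol | COc1cc(/C=C/CO)cc(OC)c1O | starting material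
7 | (S)-4-benzyl-3-{2-[4-((E)-3-hydroxyprop-1-en-1-yl)-2,6-dimethoxyphenoxy]acetyl}oxazolidin-2-one | COc1cc(/C=C/CO)cc(OC)c1OCC(=O)N1[C@@H](Cc2ccccc2)COC1=O | intermediate
8 | (S)-4-benzyl-3-{2-[4-((E)-3-[(tert-butyldimethylsilyl)oxy]prop-1-en-1-yl)-2,6-dimethoxyphenoxy]acetyl}oxazolidin-2-one | COc1cc(/C=C/CO[Si](C)(C)C(C)(C)C)cc(OC)c1OCC(=O)N1[C@@H](Cc2ccccc2)COC1=O | intermediate
9 | (Z)-O-dibutylboryl enolate of 8, boryloxy and aryloxy cis (not isolated) | CCCCB(CCCC)O/C(=C\Oc1c(OC)cc(/C=C/CO[Si](C)(C)C(C)(C)C)cc1OC)N1[C@@H](Cc2ccccc2)COC1=O | intermediate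
10 | (S)-4-benzyl-3-[(2S,3R)-3-hydroxy-3-(4-TBS-oxy-3-methoxyphenyl)-2-{4-[(E)-3-(TBS-oxy)prop-1-en-1-yl]-2,6-dimethoxyphenoxy}propanoyl]oxazolidin-2-one | COc1cc([C@@H](O)[C@@H](C(=O)N2[C@@H](Cc3ccccc3)COC2=O)Oc2c(OC)cc(/C=C/CO[Si](C)(C)C(C)(C)C)cc2OC)ccc1O[Si](C)(C)C(C)(C)C | intermediate
11 | (1R,2R)-1-(4-TBS-oxy-3-methoxyphenyl)-2-{4-[(E)-3-(TBS-oxy)prop-1-en-1-yl]-2,6-dimethoxyphenoxy}propane-1,3-diol (threo) | COc1cc([C@@H](O)[C@@H](CO)Oc2c(OC)cc(/C=C/CO[Si](C)(C)C(C)(C)C)cc2OC)ccc1O[Si](C)(C)C(C)(C)C | intermediate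
12 | (1R,2R)-3-(TBS-oxy)-1-(4-TBS-oxy-3-methoxyphenyl)-2-{4-[(E)-3-(TBS-oxy)prop-1-en-1-yl]-2,6-dimethoxyphenoxy}propan-1-ol (threo) | COc1cc([C@@H](O)[C@@H](CO[Si](C)(C)C(C)(C)C)Oc2c(OC)cc(/C=C/CO[Si](C)(C)C(C)(C)C)cc2OC)ccc1O[Si](C)(C)C(C)(C)C | intermediate
13 | (1S,2R)-3-(TBS-oxy)-1-(4-TBS-oxy-3-methoxyphenyl)-2-{4-[(E)-3-(TBS-oxy)prop-1-en-1-yl]-2,6-dimethoxyphenoxy}propyl 4-nitrobenzoate (erythro) | COc1cc([C@H](OC(=O)c2ccc(cc2)[N+](=O)[O-])[C@@H](CO[Si](C)(C)C(C)(C)C)Oc2c(OC)cc(/C=C/CO[Si](C)(C)C(C)(C)C)cc2OC)ccc1O[Si](C)(C)C(C)(C)C | intermediate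
14 | (1S,2R)-3-(TBS-oxy)-1-(4-TBS-oxy-3-methoxyphenyl)-2-{4-[(E)-3-(TBS-oxy)prop-1-en-1-yl]-2,6-dimethoxyphenoxy}propan-1-ol (erythro) | COc1cc([C@H](O)[C@@H](CO[Si](C)(C)C(C)(C)C)Oc2c(OC)cc(/C=C/CO[Si](C)(C)C(C)(C)C)cc2OC)ccc1O[Si](C)(C)C(C)(C)C | intermediate
15 | (1S,2R)-1,3-bis(TBS-oxy)-1-(4-TBS-oxy-3-methoxyphenyl)-2-{4-[(E)-3-(TBS-oxy)prop-1-en-1-yl]-2,6-dimethoxyphenoxy}propane (erythro) | COc1cc([C@H](O[Si](C)(C)C(C)(C)C)[C@@H](CO[Si](C)(C)C(C)(C)C)Oc2c(OC)cc(/C=C/CO[Si](C)(C)C(C)(C)C)cc2OC)ccc1O[Si](C)(C)C(C)(C)C | intermediate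
16 | 5-iodovanillin (4-hydroxy-3-iodo-5-methoxybenzaldehyde) | COc1cc(C=O)cc(I)c1O | starting material
17 | six-membered oxapalladacycle from 15 and 16, Pd bound to the benzylic carbon and to the aryloxide oxygen, bisphosphine not drawn (not isolated) | COc1cc([C@H](O[Si](C)(C)C(C)(C)C)[C@@H](CO[Si](C)(C)C(C)(C)C)Oc2c(OC)cc([C@@H]3[Pd]Oc4c(OC)cc(C=O)cc4[C@H]3CO[Si](C)(C)C(C)(C)C)cc2OC)ccc1O[Si](C)(C)C(C)(C)C | intermediate
18 | (2R,3S)-2-{4-[((1S,2R)-1,3-bis(TBS-oxy)-1-(4-TBS-oxy-3-methoxyphenyl)propan-2-yl)oxy]-3,5-dimethoxyphenyl}-3-[(TBS-oxy)methyl]-7-methoxy-2,3-dihydrobenzofuran-5-carbaldehyde | COc1cc([C@H](O[Si](C)(C)C(C)(C)C)[C@@H](CO[Si](C)(C)C(C)(C)C)Oc2c(OC)cc([C@@H]3Oc4c(OC)cc(C=O)cc4[C@H]3CO[Si](C)(C)C(C)(C)C)cc2OC)ccc1O[Si](C)(C)C(C)(C)C | intermediate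
19 | (2R,3S)-2-{4-[((1S,2R)-1,3-dihydroxy-1-(4-hydroxy-3-methoxyphenyl)propan-2-yl)oxy]-3,5-dimethoxyphenyl}-3-(hydroxymethyl)-7-methoxy-2,3-dihydrobenzofuran-5-carbaldehyde (CID53356209) | COc1cc([C@H](O)[C@@H](CO)Oc2c(OC)cc([C@@H]3Oc4c(OC)cc(C=O)cc4[C@H]3CO)cc2OC)ccc1O | target

## Step count and risks

Total step count: 12. Longest linear sequence: 11 steps (3 to 19 through steps 2 to 12).

**Step 11 (Proposed new method).** What may go wrong: β-hydride elimination from the benzylic palladium intermediate before C–O bond formation (a Heck-type arylation instead of annulation), or weak facial discrimination in the insertion into the acyclic 1,2-disubstituted alkene. The fallback sets out from 15 and returns at 18. It uses the known photocatalytic oxidative [3+2] cycloaddition of para-alkoxyphenols with aryl propenes, followed by exchange of the phenol oxygen for the formyl group.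
- Methoxyhydroquinone is monobenzylated at the less hindered 4-hydroxyl (BnBr, K2CO3, acetone) to 4-(benzyloxy)-2-methoxyphenol F1.
- F1 and 15 are joined with Ru(bpz)3(PF6)2 (cat.), (NH4)2S2O8, MeCN, blue light, to the trans 5-benzyloxy dihydrobenzofuran F2. This union is not catalyst-controlled, so the (2R,3S) diastereomer would have to be separated from its (2S,3R) partner by chromatography.
- Hydrogenolysis (H2, Pd/C, EtOAc) should give the 5-hydroxy dihydrobenzofuran F3.
- PhNTf2, Et3N, CH2Cl2 should give the aryl triflate F4.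
- Reductive carbonylation (Pd(OAc)2, dppp, CO, Et3SiH, Et3N, DMF, 70 °C) should convert F4 into 18.

**Step 8.** What may go wrong: ionisation of the electron-rich benzylic oxyphosphonium ion (partial retention through an SN1 pathway) or elimination instead of clean SN2 inversion. The fallback sets out from 12 and returns at 14, bypassing 13. Dess–Martin periodinane (CH2Cl2, NaHCO3, 0 °C) oxidises the benzylic alcohol to the (R)-α-aryloxy ketone F5. Chelation-controlled reduction with Zn(BH4)2 (Et2O, −20 °C) is expected to give the erythro alcohol 14, in line with the erythro preference known for reductions of β-O-4 model ketones.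

**Step 3.** What may go wrong: acyl transfer, meaning attack of the phenoxide on the exocyclic imide carbonyl with loss of the auxiliary instead of SN2 at the α-carbon. The fallback sets out from 6 and returns at 8, bypassing 5 and 7.
- Ethyl bromoacetate, K2CO3, acetone gives ethyl 2-{4-[(E)-3-hydroxyprop-1-en-1-yl]-2,6-dimethoxyphenoxy}acetate F6.
- TBSCl and imidazole give the silyl ether ethyl ester F7.
- LiOH in THF/H2O gives the aryloxyacetic acid F8.
- Activation as the mixed pivalic anhydride (pivaloyl chloride, Et3N, THF, −20 °C) and acylation of the lithium salt 4 give 8.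

Further compounds
F1 | step 11 | 4-(benzyloxy)-2-methoxyphenol | COc1cc(OCc2ccccc2)ccc1O
F2 | step 11 | (2R,3S)-5-(benzyloxy) analogue of 18 (benzyloxy in place of the formyl group) | COc1cc([C@H](O[Si](C)(C)C(C)(C)C)[C@@H](CO[Si](C)(C)C(C)(C)C)Oc2c(OC)cc([C@@H]3Oc4c(OC)cc(OCc5ccccc5)cc4[C@H]3CO[Si](C)(C)C(C)(C)C)cc2OC)ccc1O[Si](C)(C)C(C)(C)C
F3 | step 11 | (2R,3S)-5-hydroxy analogue of 18 (hydroxyl in place of the formyl group) | COc1cc([C@H](O[Si](C)(C)C(C)(C)C)[C@@H](CO[Si](C)(C)C(C)(C)C)Oc2c(OC)cc([C@@H]3Oc4c(OC)cc(O)cc4[C@H]3CO[Si](C)(C)C(C)(C)C)cc2OC)ccc1O[Si](C)(C)C(C)(C)C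
F4 | step 11 | (2R,3S)-5-(trifluoromethanesulfonyloxy) analogue of 18 | COc1cc([C@H](O[Si](C)(C)C(C)(C)C)[C@@H](CO[Si](C)(C)C(C)(C)C)Oc2c(OC)cc([C@@H]3Oc4c(OC)cc(OS(=O)(=O)C(F)(F)F)cc4[C@H]3CO[Si](C)(C)C(C)(C)C)cc2OC)ccc1O[Si](C)(C)C(C)(C)C
F5 | step 8 | (R)-3-(TBS-oxy)-1-(4-TBS-oxy-3-methoxyphenyl)-2-{4-[(E)-3-(TBS-oxy)prop-1-en-1-yl]-2,6-dimethoxyphenoxy}propan-1-one | COc1cc(C(=O)[C@@H](CO[Si](C)(C)C(C)(C)C)Oc2c(OC)cc(/C=C/CO[Si](C)(C)C(C)(C)C)cc2OC)ccc1O[Si](C)(C)C(C)(C)C
F6 | step 3 | ethyl 2-{4-[(E)-3-hydroxyprop-1-en-1-yl]-2,6-dimethoxyphenoxy}acetate | CCOC(=O)COc1c(OC)cc(/C=C/CO)cc1OC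
F7 | step 3 | ethyl 2-{4-[(E)-3-(TBS-oxy)prop-1-en-1-yl]-2,6-dimethoxyphenoxy}acetate | CCOC(=O)COc1c(OC)cc(/C=C/CO[Si](C)(C)C(C)(C)C)cc1OC
F8 | step 3 | 2-{4-[(E)-3-(TBS-oxy)prop-1-en-1-yl]-2,6-dimethoxyphenoxy}acetic acid | OC(=O)COc1c(OC)cc(/C=C/CO[Si](C)(C)C(C)(C)C)cc1OC
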